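**Retrosynthetic overview**
- The oxirane is closed last: the tertiary C3′ alkoxide displaces a C2′ mesylate with inversion (erythro hydroxy mesylate → trans epoxide).
- The C5′ carbinol comes from a β‑hydroxy enone by hydroxyl‑directed 1,3‑anti reduction; the enone is unmasked from an isoxazoline by N–O cleavage.
- The aryl ether is made by SN2 of 7‑hydroxy‑8‑methoxycoumarin (bought with the coumarin ring in place) on a primary mesylate.
- Key ring: the isoxazoline, from a nitrile oxide [3+2] cycloaddition to an isopropenyl dioxolane; it forms C3′–O and C4′–C5′, and the bought C2′ centre sets the face.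
- All chirality derives from methyl (S)‑glycerate acetonide (L‑serine series). Ring order: isoxazoline (made, later opened), then oxirane.

Assumption: hydrangetin (7‑hydroxy‑8‑methoxycoumarin), methyl (S)‑2,2‑dimethyl‑1,3‑dioxolane‑4‑carboxylate and 3‑methylbut‑2‑enal are catalogue items. Side‑chain locants C1′–C7′ count from the ArO–CH2 carbon.

**Step 1**
Reactants: 1 methyl (4S)-2,2-dimethyl-1,3-dioxolane-4-carboxylate
Product: 3 1-[(4S)-2,2-dimethyl-1,3-dioxolan-4-yl]ethan-1-one, via Weinreb amide 2 (not isolated)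
Conditions: MeNH(OMe)·HCl, i-PrMgCl, THF, −20 °C; then MeMgBr, −20 → 0 °C; aq. NH4Cl
Reagents that add atoms: methylmagnesium bromide, C[Mg]Br; N,O-dimethylhydroxylamine hydrochloride, CNOC.Cl (its atoms stay in 2 only)
Why: One‑pot Weinreb ketone synthesis, in which the chelated tetrahedral adduct of the N‑methoxy‑N‑methylamide with MeMgBr stops at the ketone and the bought C4 stereocentre is not enolised at −20 to 0 °C.

**Step 2**
Reactants: 3 1-[(4S)-2,2-dimethyl-1,3-dioxolan-4-yl]ethan-1-one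
Product: 4 (4R)-2,2-dimethyl-4-(prop-1-en-2-yl)-1,3-dioxolane
Conditions: Ph3PCH3Br, KN(SiMe3)2, THF, −78 → 0 °C
Reagents that add atoms: methyltriphenylphosphonium bromide, C[P+](c1ccccc1)(c1ccccc1)c1ccccc1.[Br-]
Why: Wittig methylenation with a salt‑free ylide at low temperature converts acetyl into isopropenyl without epimerising the α‑alkoxy centre (the descriptor changes from S to R only through the priority change).

**Step 3**
Reactants: 5 3-methylbut-2-enal
Product: 6 (E)-3-methylbut-2-enal oxime (E/Z mixture used as such)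
Conditions: NH2OH (50% aq.), EtOH, 0 °C → rt
Reagents that add atoms: hydroxylamine, NO
Why: Oxime condensation gives the nitrile oxide precursor; no stereocentre is involved and both oxime isomers lead to the same dipole.

**Step 4**
Reactants: 4 (4R)-2,2-dimethyl-4-(prop-1-en-2-yl)-1,3-dioxolane; 6 (E)-3-methylbut-2-enal oxime
Product: 8 (5R)-5-[(4S)-2,2-dimethyl-1,3-dioxolan-4-yl]-5-methyl-3-(2-methylprop-1-en-1-yl)-4,5-dihydro-1,2-oxazole, via nitrile oxide 7 (not isolated)
Conditions: aq. NaOCl, CH2Cl2, 0 °C → rt, slow addition of 6 (2 equiv)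
Reagents that add atoms: none
Why: Huisgen 1,3‑dipolar cycloaddition of the nitrile oxide made in situ places oxygen on the disubstituted alkene carbon, and the dioxolane centre directs the face through the inside‑alkoxy transition state (ring C–O inside, CH2 anti, H outside next to the geminal methyl), so the new quaternary centre is 5R (erythro adduct, about 5–9:1 expected, minor isomer removed on silica).

**Step 5**
Reactants: 8 (5R)-5-[(4S)-2,2-dimethyl-1,3-dioxolan-4-yl]-5-methyl-3-(2-methylprop-1-en-1-yl)-4,5-dihydro-1,2-oxazole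
Product: 9 (1S)-1-[(5R)-5-methyl-3-(2-methylprop-1-en-1-yl)-4,5-dihydro-1,2-oxazol-5-yl]ethane-1,2-diol
Conditions: 80% aq. AcOH, 40 °C
Reagents that add atoms: none
Why: Acid‑catalysed acetal hydrolysis frees the 1,2‑diol while the acid‑stable isoxazoline keeps the tertiary alcohol and the future enone masked, so no stereocentre is touched.

**Step 6**
Reactants: 9 (1S)-1-[(5R)-5-methyl-3-(2-methylprop-1-en-1-yl)-4,5-dihydro-1,2-oxazol-5-yl]ethane-1,2-diol
Product: 10 (1S)-1-[(5R)-5-methyl-3-(2-methylprop-1-en-1-yl)-4,5-dihydro-1,2-oxazol-5-yl]ethane-1,2-diyl dimethanesulfonate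
Conditions: MsCl (2.5 equiv), Et3N, CH2Cl2, 0 °C
Reagents that add atoms: methanesulfonyl chloride, CS(=O)(=O)Cl
Why: Sulfonylation through sulfene esterifies both hydroxyls, the hindered secondary one included, with retention because no C–O bond is broken.

**Step 7**
Reactants: 10 (1S)-1-[(5R)-5-methyl-3-(2-methylprop-1-en-1-yl)-4,5-dihydro-1,2-oxazol-5-yl]ethane-1,2-diyl dimethanesulfonate; 11 7-hydroxy-8-methoxy-2H-chromen-2-one (hydrangetin)
Product: 12 (1S)-2-[(8-methoxy-2-oxo-2H-chromen-7-yl)oxy]-1-[(5R)-5-methyl-3-(2-methylprop-1-en-1-yl)-4,5-dihydro-1,2-oxazol-5-yl]ethyl methanesulfonate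
Conditions: K2CO3, DMF, 70 °C
Reagents that add atoms: none
Why: Williamson SN2 etherification in which the phenoxide displaces only the primary mesylate, the secondary one being flanked by a quaternary carbon and inert to intermolecular substitution, so both stereocentres are unchanged.

**Step 8**
Reactants: 12 (1S)-2-[(8-methoxy-2-oxo-2H-chromen-7-yl)oxy]-1-[(5R)-5-methyl-3-(2-methylprop-1-en-1-yl)-4,5-dihydro-1,2-oxazol-5-yl]ethyl methanesulfonate
Product: 14 (2S,3R)-3-hydroxy-1-[(8-methoxy-2-oxo-2H-chromen-7-yl)oxy]-3,7-dimethyl-5-oxooct-6-en-2-yl methanesulfonate, via hydroxy imine 13 (not isolated)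
Conditions: Mo(CO)6, B(OH)3, MeCN–H2O (10:1), 75 °C
Reagents that add atoms: water, O
Why: Reductive N–O cleavage of the isoxazoline by Mo(CO)6 and hydrolysis of the resulting β‑hydroxy imine unmask the tertiary aldol as its enone without touching the C=C bonds, the coumarin or the mesylate, the B(OH)3 buffer trapping ammonia so that the tertiary alcohol does not yet close onto the mesylate.

**Step 9**
Reactants: 14 (2S,3R)-3-hydroxy-1-[(8-methoxy-2-oxo-2H-chromen-7-yl)oxy]-3,7-dimethyl-5-oxooct-6-en-2-yl methanesulfonate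
Product: 15 (2S,3R,5R)-3,5-dihydroxy-1-[(8-methoxy-2-oxo-2H-chromen-7-yl)oxy]-3,7-dimethyloct-6-en-2-yl methanesulfonate
Conditions: Me4NBH(OAc)3, MeCN–AcOH (1:1), −30 °C
Reagents that add atoms: none
Why: Evans–Saksena hydroxyl‑directed reduction delivers hydride intramolecularly from the boron bound to the tertiary alcohol through a chair with the large C2 branch equatorial and the methyl axial, giving the 1,3‑anti diol (5R) by 1,2‑reduction only, with the lactone untouched.

**Step 10**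
Reactants: 15 (2S,3R,5R)-3,5-dihydroxy-1-[(8-methoxy-2-oxo-2H-chromen-7-yl)oxy]-3,7-dimethyloct-6-en-2-yl methanesulfonate
Product: 16 7-{[(2R,3R)-3-[(2R)-2-hydroxy-4-methylpent-3-en-1-yl]-3-methyloxiran-2-yl]methoxy}-8-methoxy-2H-chromen-2-one
Conditions: K2CO3, MeOH, 0 °C → rt
Reagents that add atoms: none
Why: Intramolecular Williamson (3‑exo‑tet) closure in which the tertiary alkoxide displaces the vicinal secondary mesylate with inversion at C2′, turning the erythro hydroxy mesylate into the trans (2R,3R) oxirane faster than the C5′ hydroxyl can form a tetrahydrofuran.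

**Compound list**
1 | methyl (4S)-2,2-dimethyl-1,3-dioxolane-4-carboxylate | COC(=O)[C@@H]1COC(C)(C)O1 | starting material
2 | (4S)-N-methoxy-N,2,2-trimethyl-1,3-dioxolane-4-carboxamide (Weinreb amide) | CON(C)C(=O)[C@@H]1COC(C)(C)O1 | intermediate (not isolated)
3 | 1-[(4S)-2,2-dimethyl-1,3-dioxolan-4-yl]ethan-1-one | CC(=O)[C@@H]1COC(C)(C)O1 | intermediate
4 | (4R)-2,2-dimethyl-4-(prop-1-en-2-yl)-1,3-dioxolane | C=C(C)[C@@H]1COC(C)(C)O1 | intermediate
5 | 3-methylbut-2-enal | CC(C)=CC=O | starting material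
6 | (E)-3-methylbut-2-enal oxime | CC(C)=C/C=N/O | intermediate
7 | 3-methylbut-2-enenitrile oxide | CC(C)=CC#[N+][O-] | intermediate (not isolated)
8 | (5R)-5-[(4S)-2,2-dimethyl-1,3-dioxolan-4-yl]-5-methyl-3-(2-methylprop-1-en-1-yl)-4,5-dihydro-1,2-oxazole | CC(C)=CC1=NO[C@](C)(C1)[C@@H]2COC(C)(C)O2 | intermediate
9 | (1S)-1-[(5R)-5-methyl-3-(2-methylprop-1-en-1-yl)-4,5-dihydro-1,2-oxazol-5-yl]ethane-1,2-diol | CC(C)=CC1=NO[C@](C)(C1)[C@@H](O)CO | intermediate
10 | (1S)-1-[(5R)-5-methyl-3-(2-methylprop-1-en-1-yl)-4,5-dihydro-1,2-oxazol-5-yl]ethane-1,2-diyl dimethanesulfonate | CC(C)=CC1=NO[C@](C)(C1)[C@@H](OS(C)(=O)=O)COS(C)(=O)=O | intermediate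
11 | 7-hydroxy-8-methoxy-2H-chromen-2-one (hydrangetin) | COc1c(O)ccc2ccc(=O)oc12 | starting material
12 | (1S)-2-[(8-methoxy-2-oxo-2H-chromen-7-yl)oxy]-1-[(5R)-5-methyl-3-(2-methylprop-1-en-1-yl)-4,5-dihydro-1,2-oxazol-5-yl]ethyl methanesulfonate | COc1c(OC[C@H](OS(C)(=O)=O)[C@@]3(C)CC(C=C(C)C)=NO3)ccc2ccc(=O)oc12 | intermediate
13 | (2S,3R)-3-hydroxy-5-imino-1-[(8-methoxy-2-oxo-2H-chromen-7-yl)oxy]-3,7-dimethyloct-6-en-2-yl methanesulfonate | COc1c(OC[C@H](OS(C)(=O)=O)[C@](C)(O)CC(=N)C=C(C)C)ccc2ccc(=O)oc12 | intermediate (not isolated)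
14 | (2S,3R)-3-hydroxy-1-[(8-methoxy-2-oxo-2H-chromen-7-yl)oxy]-3,7-dimethyl-5-oxooct-6-en-2-yl methanesulfonate | COc1c(OC[C@H](OS(C)(=O)=O)[C@](C)(O)CC(=O)C=C(C)C)ccc2ccc(=O)oc12 | intermediate
15 | (2S,3R,5R)-3,5-dihydroxy-1-[(8-methoxy-2-oxo-2H-chromen-7-yl)oxy]-3,7-dimethyloct-6-en-2-yl methanesulfonate | COc1c(OC[C@H](OS(C)(=O)=O)[C@](C)(O)C[C@@H](O)C=C(C)C)ccc2ccc(=O)oc12 | intermediate
16 | 7-{[(2R,3R)-3-[(2R)-2-hydroxy-4-methylpent-3-en-1-yl]-3-methyloxiran-2-yl]methoxy}-8-methoxy-2H-chromen-2-one | COc1c(OC[C@H]2O[C@]2(C)C[C@@H](O)C=C(C)C)ccc2ccc(=O)oc12 | target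

**Step count and risks**

Total step count: 10. Longest linear sequence: 9 steps (1 → 3 → 4 → 8 → 9 → 10 → 12 → 14 → 15 → 16); the oxime (step 3) is a one‑step side branch.

The three steps most likely to fail are steps 4, 7 and 9.

Step 4 can fail because the nitrile oxide may dimerise to the furoxan faster than it adds to the hindered 1,1‑disubstituted alkene, and the facial bias of an allylic ether is only moderate. The fallback sets out from ketone 3 and builds the tertiary carbinol by an open‑chain Felkin–Anh aldol instead of a cycloaddition. A BF3·OEt2‑promoted Mukaiyama addition of 2‑(trimethylsilyloxy)‑4‑methylpenta‑1,3‑diene (CH2Cl2, −78 °C) gives (6R)-6-[(4S)-2,2-dimethyl-1,3-dioxolan-4-yl]-6-hydroxy-2-methylhept-2-en-4-one F1. Brief 80% aq. AcOH at room temperature (kept mild to avoid cyclodehydration to a furan) frees (6R,7S)-6,7,8-trihydroxy-2,6-dimethyloct-2-en-4-one F2. Mitsunobu etherification of its primary hydroxyl with 11 (PPh3, DIAD, THF, 0 °C) gives 7-{[(2S,3R)-2,3-dihydroxy-3,7-dimethyl-5-oxooct-6-en-1-yl]oxy}-8-methoxy-2H-chromen-2-one F3. MsCl/Et3N at −20 °C, which takes the secondary and leaves the tertiary hydroxyl, brings the material back to the route at 14.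

Step 7 can fail because the primary mesylate is β‑branched and next to a second mesylate, so substitution may be slow and phenoxide attack at sulfur or elimination may compete. The fallback sets out from diol 9 and makes the aryl ether by redox condensation instead of sulfonate displacement. Mitsunobu reaction with 11 (PPh3, DIAD, THF, 0 °C → rt) at the primary hydroxyl gives 7-{(2S)-2-hydroxy-2-[(5R)-5-methyl-3-(2-methylprop-1-en-1-yl)-4,5-dihydro-1,2-oxazol-5-yl]ethoxy}-8-methoxy-2H-chromen-2-one F4. Mesylation of its single remaining hydroxyl (MsCl, Et3N, CH2Cl2, 0 °C) returns to the route at 12.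

Step 9 can fail because the directing carbinol is tertiary, so the anti selectivity rests only on the methyl versus branched‑alkyl difference in the chair. The fallback sets out from 14 and replaces the borohydride by a silicon‑tethered hydride. Silylation of the tertiary hydroxyl with i‑Pr2SiHCl/imidazole gives (2S,3R)-3-{[di(propan-2-yl)silyl]oxy}-1-[(8-methoxy-2-oxo-2H-chromen-7-yl)oxy]-3,7-dimethyl-5-oxooct-6-en-2-yl methanesulfonate F5. SnCl4‑catalysed intramolecular hydrosilylation (CH2Cl2, −80 °C), in which the bulky silyl unit enforces the anti chair, gives (1S)-2-[(8-methoxy-2-oxo-2H-chromen-7-yl)oxy]-1-[(4R,6R)-4-methyl-6-(2-methylprop-1-en-1-yl)-2,2-di(propan-2-yl)-1,3,2-dioxasilinan-4-yl]ethyl methanesulfonate F6. HF·pyridine in THF removes the silylene and returns to the route at 15.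

**Further compounds**
F1 | step 4 | (6R)-6-[(4S)-2,2-dimethyl-1,3-dioxolan-4-yl]-6-hydroxy-2-methylhept-2-en-4-one | CC(C)=CC(=O)C[C@@](C)(O)[C@@H]1COC(C)(C)O1
F2 | step 4 | (6R,7S)-6,7,8-trihydroxy-2,6-dimethyloct-2-en-4-one | CC(C)=CC(=O)C[C@@](C)(O)[C@@H](O)CO
F3 | step 4 | 7-{[(2S,3R)-2,3-dihydroxy-3,7-dimethyl-5-oxooct-6-en-1-yl]oxy}-8-methoxy-2H-chromen-2-one | COc1c(OC[C@H](O)[C@](C)(O)CC(=O)C=C(C)C)ccc2ccc(=O)oc12
F4 | step 7 | 7-{(2S)-2-hydroxy-2-[(5R)-5-methyl-3-(2-methylprop-1-en-1-yl)-4,5-dihydro-1,2-oxazol-5-yl]ethoxy}-8-methoxy-2H-chromen-2-one | COc1c(OC[C@H](O)[C@@]3(C)CC(C=C(C)C)=NO3)ccc2ccc(=O)oc12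
F5 | step 9 | (2S,3R)-3-{[di(propan-2-yl)silyl]oxy}-1-[(8-methoxy-2-oxo-2H-chromen-7-yl)oxy]-3,7-dimethyl-5-oxooct-6-en-2-yl methanesulfonate | COc1c(OC[C@H](OS(C)(=O)=O)[C@](C)(O[SiH](C(C)C)C(C)C)CC(=O)C=C(C)C)ccc2ccc(=O)oc12
F6 | step 9 | (1S)-2-[(8-methoxy-2-oxo-2H-chromen-7-yl)oxy]-1-[(4R,6R)-4-methyl-6-(2-methylprop-1-en-1-yl)-2,2-di(propan-2-yl)-1,3,2-dioxasilinan-4-yl]ethyl methanesulfonate | COc1c(OC[C@H](OS(C)(=O)=O)[C@@]3(C)C[C@H](C=C(C)C)O[Si](C(C)C)(C(C)C)O3)ccc2ccc(=O)oc12
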